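## Retrosynthetic overview
1. Target ⇒ (H+ exchange, O-benzyl hydrogenolysis) 3'-O-benzyl trisulfate ⇒ two ArO–S bonds at O7 and O4', with the 5-OH shielded by chelation ⇒ Pd(0) deallylation of a 5,7,4'-tri-O-allyl-3'-O-benzyl flavonol 3-sulfate.
2. Key disconnection (new step): the C3–OSO3 bond and the O1–C2 ring closure are made together from an open 2'-hydroxy-1,3-diaryl-1,3-diketone and peroxodisulfate.
3. Diketone ⇒ Baker–Venkataraman O→C acyl shift (future C2–C3 bond) of an aryl ester ⇒ di-O-allyl phloroacetophenone + 4-O-allyl-3-O-benzyl protocatechuic acid.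
4. Ring order: rings A and B are bought (phloroacetophenone, protocatechualdehyde); ring C is the only ring built, and it closes in the new step.

Assumption: the target has no stereogenic element, so "single enantiomer" needs no action; sulfate half-esters travel as Bu4N+ salts and the acid form of the SMILES is released only in the last step; (Bu4N)2S2O8 is taken as an available reagent (the known salt from K2S2O8 and Bu4NHSO4).

## Route

Step 1
Reactants: 1 2,4,6-trihydroxyacetophenone
Product: 2 1-[2,4-bis(allyloxy)-6-hydroxyphenyl]ethanone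
Conditions: allyl bromide (2.1 equiv), K2CO3 (2.2 equiv), acetone, reflux
Reagents that add atoms: allyl bromide, C=CCBr
Why: Williamson etherification stops at the di-ether because the last ortho-OH is locked in a hydrogen bond to the acetyl C=O, as in the standard 4,6-di-O-alkylation of phloroacetophenone.

Step 2
Reactants: 3 3,4-dihydroxybenzaldehyde
Product: 4 4-(allyloxy)-3-hydroxybenzaldehyde
Conditions: allyl bromide (1.05 equiv), NaHCO3 (1.5 equiv), DMF, 40 °C
Reagents that add atoms: allyl bromide, C=CCBr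
Why: Regioselective Williamson etherification works because the weak base ionises only the more acidic 4-OH para to the formyl group.

Step 3
Reactants: 4 4-(allyloxy)-3-hydroxybenzaldehyde
Product: 5 4-(allyloxy)-3-(benzyloxy)benzaldehyde
Conditions: BnBr (1.1 equiv), K2CO3 (1.5 equiv), DMF, 23 °C
Reagents that add atoms: benzyl bromide, BrCc1ccccc1
Why: Plain Williamson benzylation of the only remaining phenol places the one group that must last to the end on O3'.

Step 4
Reactants: 5 4-(allyloxy)-3-(benzyloxy)benzaldehyde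
Product: 6 4-(allyloxy)-3-(benzyloxy)benzoic acid
Conditions: NaClO2, NaH2PO4, 2-methyl-2-butene, t-BuOH/H2O, 0 → 23 °C
Reagents that add atoms: sodium chlorite, [Na+].[O-]Cl=O
Why: Pinnick oxidation converts the aldehyde to the acid while the alkene scavenger removes HOCl, so the allyl C=C and the electron-rich ring are spared.

Step 5
Reactants: 2 1-[2,4-bis(allyloxy)-6-hydroxyphenyl]ethanone; 6 4-(allyloxy)-3-(benzyloxy)benzoic acid
Product: 7 2-acetyl-3,5-bis(allyloxy)phenyl 4-(allyloxy)-3-(benzyloxy)benzoate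
Conditions: DCC (1.1 equiv), DMAP (0.2 equiv), CH2Cl2, 0 → 23 °C
Reagents that add atoms: none
Why: Steglich esterification through the acyl-pyridinium species acylates even the chelated ortho-phenol under neutral conditions.

Step 6
Reactants: 7 2-acetyl-3,5-bis(allyloxy)phenyl 4-(allyloxy)-3-(benzyloxy)benzoate
Product: 8 1-[2,4-bis(allyloxy)-6-hydroxyphenyl]-3-[4-(allyloxy)-3-(benzyloxy)phenyl]propane-1,3-dione
Conditions: LiHMDS (2.5 equiv), THF, −78 → 0 °C; AcOH quench
Reagents that add atoms: none
Why: In the Baker–Venkataraman rearrangement the acetyl enolate attacks the neighbouring ester intramolecularly, and the stabilised diketonate drives the acyl shift; LiHMDS does not isomerise the allyl ethers.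

Step 7
Reactants: 8 1-[2,4-bis(allyloxy)-6-hydroxyphenyl]-3-[4-(allyloxy)-3-(benzyloxy)phenyl]propane-1,3-dione
Product: 10 tetrabutylammonium 5,7-bis(allyloxy)-2-[4-(allyloxy)-3-(benzyloxy)phenyl]-4-oxo-4H-chromen-3-yl sulfate, via sulfooxy diketone salt 9 (not isolated)
Conditions: Bu4NOH (1.0 equiv, MeOH; strip with toluene); (Bu4N)2S2O8 (1.2 equiv), MeCN, 0 → 23 °C, dark, Ar; then AcOH (10 vol %), 45 °C
Reagents that add atoms: bis(tetrabutylammonium) peroxodisulfate, CCCC[N+](CCCC)(CCCC)CCCC.CCCC[N+](CCCC)(CCCC)CCCC.[O-]S(=O)(=O)OOS(=O)(=O)[O-]; tetrabutylammonium hydroxide, CCCC[N+](CCCC)(CCCC)CCCC.[OH-]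
Why: Proposed new method: an Elbs-type C-sulfooxylation of a 1,3-diketonate coupled to cyclodehydration, in which the soft central carbon of the Bu4N+ diketonate of 8 attacks one peroxide oxygen of S2O8(2−) in SN2 fashion and expels SO4(2−), so the C3–O bond is formed already carrying its sulfate (9, a racemic and labile centre that is erased at once); the 2-substituted diketone is now twisted and mostly ketonic, so the ortho-phenol adds to the aroyl C=O and water is lost under AcOH buffering to close ring C as the aromatic pyranone 10, which has no acidic C–H left and is inert to further oxidant; one equivalent of base leaves the chelated phenol protonated so ring attack para to it stays slow, and dark, metal-free conditions at ≤ 45 °C keep sulfate-radical chemistry away from the allyl and benzyl ethers; the closest known reaction types are the Elbs peroxodisulfate oxidation of phenolates and pyridones and the α-acyloxylation or α-sulfonyloxylation of 1,3-dicarbonyl enolates with diacyl or bis(arylsulfonyl) peroxides.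

Step 8
Reactants: 10 tetrabutylammonium 5,7-bis(allyloxy)-2-[4-(allyloxy)-3-(benzyloxy)phenyl]-4-oxo-4H-chromen-3-yl sulfate
Product: 11 tetrabutylammonium 2-[3-(benzyloxy)-4-hydroxyphenyl]-5,7-dihydroxy-4-oxo-4H-chromen-3-yl sulfate
Conditions: Pd(PPh3)4 (10 mol %), morpholine (15 equiv), THF/MeOH, 23 °C; pH 5 buffer work-up
Reagents that add atoms: none
Why: In this Tsuji–Trost deallylation Pd(0) ionises the three aryl allyl ethers and morpholine traps the π-allyl units, under neutral conditions that touch neither the benzyl ether nor the anionic sulfate.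

Step 9
Reactants: 11 tetrabutylammonium 2-[3-(benzyloxy)-4-hydroxyphenyl]-5,7-dihydroxy-4-oxo-4H-chromen-3-yl sulfate
Product: 12 tris(tetrabutylammonium) 3'-O-benzylquercetin 3,7,4'-trisulfate
Conditions: SO3·pyridine (6 equiv), pyridine, 23 °C; aq. Bu4NOH to pH 7, CH2Cl2 extraction, Sephadex LH-20
Reagents that add atoms: sulfur trioxide pyridine complex, [O-]S(=O)(=O)[n+]1ccccc1; tetrabutylammonium hydroxide, CCCC[N+](CCCC)(CCCC)CCCC.[OH-]
Why: O-sulfation with an SO3–amine complex takes the free 7- and 4'-phenols, while the 5-OH is hydrogen-bonded to C4=O and is left alone under mild conditions, as is usual for flavonoids; the cation swap also removes pyridine before the Pd step.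

Step 10
Reactants: 12 tris(tetrabutylammonium) 3'-O-benzylquercetin 3,7,4'-trisulfate
Product: 14 quercetin 3,4',7-trissulfate in the free acid form (target), via tris(tetrabutylammonium) quercetin trisulfate 13 (not isolated)
Conditions: H2 (1 atm), 10% Pd/C, MeOH, 23 °C; filter; Dowex 50W-X8 (H+ form), H2O, 4 °C; freeze-dry at once
Reagents that add atoms: none
Why: Neutral catalytic hydrogenolysis cleaves the aryl benzyl ether without touching sulfate esters or the flavone C2=C3 bond, and brief cold cation exchange swaps Bu4N+ for H+ before acid hydrolysis can start.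

## Compound list
1 | 2,4,6-trihydroxyacetophenone (achiral) | CC(=O)c1c(O)cc(O)cc1O | starting material
2 | 1-[2,4-bis(allyloxy)-6-hydroxyphenyl]ethanone (achiral) | CC(=O)c1c(O)cc(OCC=C)cc1OCC=C | intermediate
3 | 3,4-dihydroxybenzaldehyde (achiral) | O=Cc1ccc(O)c(O)c1 | starting material
4 | 4-(allyloxy)-3-hydroxybenzaldehyde (achiral) | O=Cc1ccc(OCC=C)c(O)c1 | intermediate
5 | 4-(allyloxy)-3-(benzyloxy)benzaldehyde (achiral) | O=Cc1ccc(OCC=C)c(OCc2ccccc2)c1 | intermediate
6 | 4-(allyloxy)-3-(benzyloxy)benzoic acid (achiral) | OC(=O)c1ccc(OCC=C)c(OCc2ccccc2)c1 | intermediate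
7 | 2-acetyl-3,5-bis(allyloxy)phenyl 4-(allyloxy)-3-(benzyloxy)benzoate (achiral) | CC(=O)c1c(OC(=O)c2ccc(OCC=C)c(OCc3ccccc3)c2)cc(OCC=C)cc1OCC=C | intermediate
8 | 1-[2,4-bis(allyloxy)-6-hydroxyphenyl]-3-[4-(allyloxy)-3-(benzyloxy)phenyl]propane-1,3-dione (drawn as diketo tautomer, achiral) | O=C(CC(=O)c1ccc(OCC=C)c(OCc2ccccc2)c1)c1c(O)cc(OCC=C)cc1OCC=C | intermediate
9 | tetrabutylammonium 1-[2,4-bis(allyloxy)-6-hydroxyphenyl]-3-[4-(allyloxy)-3-(benzyloxy)phenyl]-1,3-dioxopropan-2-yl sulfate (racemic, labile C2; not isolated) | CCCC[N+](CCCC)(CCCC)CCCC.O=C(c1ccc(OCC=C)c(OCc2ccccc2)c1)C(OS(=O)(=O)[O-])C(=O)c1c(O)cc(OCC=C)cc1OCC=C | intermediate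
10 | tetrabutylammonium 5,7-bis(allyloxy)-2-[4-(allyloxy)-3-(benzyloxy)phenyl]-4-oxo-4H-chromen-3-yl sulfate (achiral) | CCCC[N+](CCCC)(CCCC)CCCC.O=c1c(OS(=O)(=O)[O-])c(-c2ccc(OCC=C)c(OCc3ccccc3)c2)oc2cc(OCC=C)cc(OCC=C)c12 | intermediate
11 | tetrabutylammonium 2-[3-(benzyloxy)-4-hydroxyphenyl]-5,7-dihydroxy-4-oxo-4H-chromen-3-yl sulfate (achiral) | CCCC[N+](CCCC)(CCCC)CCCC.O=c1c(OS(=O)(=O)[O-])c(-c2ccc(O)c(OCc3ccccc3)c2)oc2cc(O)cc(O)c12 | intermediate
12 | tris(tetrabutylammonium) 3'-O-benzylquercetin 3,7,4'-trisulfate (achiral) | CCCC[N+](CCCC)(CCCC)CCCC.CCCC[N+](CCCC)(CCCC)CCCC.CCCC[N+](CCCC)(CCCC)CCCC.O=c1c(OS(=O)(=O)[O-])c(-c2ccc(OS(=O)(=O)[O-])c(OCc3ccccc3)c2)oc2cc(OS(=O)(=O)[O-])cc(O)c12 | intermediate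
13 | tris(tetrabutylammonium) quercetin 3,7,4'-trisulfate (achiral; not isolated) | CCCC[N+](CCCC)(CCCC)CCCC.CCCC[N+](CCCC)(CCCC)CCCC.CCCC[N+](CCCC)(CCCC)CCCC.O=c1c(OS(=O)(=O)[O-])c(-c2ccc(OS(=O)(=O)[O-])c(O)c2)oc2cc(OS(=O)(=O)[O-])cc(O)c12 | intermediate
14 | quercetin 3,4',7-trissulfate, free acid form (achiral) | O=c1c(OS(=O)(=O)O)c(-c2ccc(OS(=O)(=O)O)c(O)c2)oc2cc(OS(=O)(=O)O)cc(O)c12 | target

## Step count and risks
Total step count: 10.
Longest linear sequence: 9 steps (3 → 14, steps 2–10).

**Step 7 (the proposed new step).**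
- Risks: single-electron oxidation of the diketonate (dimers), Elbs-type attack on ring A para to the free phenol, retro-Claisen cleavage of 9, or slow ring closure.
- The fallback uses known chemistry only, sets out from 8 and comes back to the route at 12.
- Compound 8 is cyclodehydrated with catalytic p-TsOH in toluene at 80 °C to the flavone 5,7-bis(allyloxy)-2-[4-(allyloxy)-3-(benzyloxy)phenyl]-4H-chromen-4-one F1.
- C3 is lithiated with LDA (THF, −78 °C), trapped with B(OMe)3 and oxidised with H2O2/AcOH at 0 °C to the flavonol 5,7-bis(allyloxy)-2-[4-(allyloxy)-3-(benzyloxy)phenyl]-3-hydroxy-4H-chromen-4-one F2.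
- Pd(PPh3)4/morpholine removes the three allyl groups to give 3'-O-benzylquercetin F3.
- Excess SO3·pyridine in pyridine then sulfates O3, O7 and O4' together (5-OH stays chelated), and Bu4NOH work-up gives 12.

**Step 9.**
- Risks: incomplete sulfation at the hindered O4', or partial 5-O-sulfation, would give a mixture of polyanions that is hard to separate.
- The fallback switches to masked sulfate diesters, sets out from 11 and comes back at 12.
- Compound 11 is treated with 2,2,2-trichloroethyl chlorosulfate, Et3N and DMAP in THF at 0 °C. This gives tetrabutylammonium 2-{3-(benzyloxy)-4-[(2,2,2-trichloroethoxy)sulfonyloxy]phenyl}-5-hydroxy-4-oxo-7-[(2,2,2-trichloroethoxy)sulfonyloxy]-4H-chromen-3-yl sulfate F4.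
- F4 runs on silica, so regioisomers can be removed.
- Zn dust/HCO2NH4 in MeOH then unmasks both sulfates reductively, and Bu4NOH exchange gives 12.

**Step 10.**
- Risks: the trianion may foul or slow Pd/C, and long exposure risks C2=C3 reduction or sulfate loss.
- The fallback reverses the order of events, sets out from 11 and comes back at 13.
- The benzyl ether is hydrogenolysed at the monosulfate stage (H2, Pd/C, MeOH) to tetrabutylammonium quercetin 3-sulfate F5.
- F5 is then sulfated with Bu4NHSO4/DCC in pyridine (4 → 23 °C). This method follows the innate order 7 > 4' and leaves the 3'-OH (next to the new 4'-sulfate) and the chelated 5-OH free, giving 13.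
- Compound 13 goes through the same cold H+ exchange to 14.

Further compounds
F1 | step 7 | 5,7-bis(allyloxy)-2-[4-(allyloxy)-3-(benzyloxy)phenyl]-4H-chromen-4-one | O=c1cc(-c2ccc(OCC=C)c(OCc3ccccc3)c2)oc2cc(OCC=C)cc(OCC=C)c12
F2 | step 7 | 5,7-bis(allyloxy)-2-[4-(allyloxy)-3-(benzyloxy)phenyl]-3-hydroxy-4H-chromen-4-one | O=c1c(O)c(-c2ccc(OCC=C)c(OCc3ccccc3)c2)oc2cc(OCC=C)cc(OCC=C)c12
F3 | step 7 | 3'-O-benzylquercetin, 2-[3-(benzyloxy)-4-hydroxyphenyl]-3,5,7-trihydroxy-4H-chromen-4-one | O=c1c(O)c(-c2ccc(O)c(OCc3ccccc3)c2)oc2cc(O)cc(O)c12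
F4 | step 9 | tetrabutylammonium 2-{3-(benzyloxy)-4-[(2,2,2-trichloroethoxy)sulfonyloxy]phenyl}-5-hydroxy-4-oxo-7-[(2,2,2-trichloroethoxy)sulfonyloxy]-4H-chromen-3-yl sulfate | CCCC[N+](CCCC)(CCCC)CCCC.O=c1c(OS(=O)(=O)[O-])c(-c2ccc(OS(=O)(=O)OCC(Cl)(Cl)Cl)c(OCc3ccccc3)c2)oc2cc(OS(=O)(=O)OCC(Cl)(Cl)Cl)cc(O)c12
F5 | step 10 | tetrabutylammonium quercetin 3-sulfate | CCCC[N+](CCCC)(CCCC)CCCC.O=c1c(OS(=O)(=O)[O-])c(-c2ccc(O)c(O)c2)oc2cc(O)cc(O)c12
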